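**Retrosynthetic overview**

1. The target is (3S,5S)-1-(3,4-dimethoxyphenyl)-5-hydroxydecan-3-yl acetate (decane locants: C1 benzylic, C3 the acetoxy carbon, C5 the hydroxy carbon). The last operations are acetylation of O3 and removal of a triethylsilyl group from O5.
2. Feature: the segment C2–C6 with O3 and O5 is an anti-1,3-diol core that is C2-symmetric about C4. In the corresponding diepoxide the two oxiranes, and so O3 and O5, are homotopic and differ only through the order in which they are opened.
3. Key disconnections: C6–C7 (butyl nucleophile) and C1–C2 (3,4-dimethoxybenzyl nucleophile), both at the terminal carbons of (2R,4R)-1,2:4,5-diepoxypentane, with Et3SiCl capturing the first alkoxide between the two openings in one flask.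
4. Rings: the arene is bought and the target is otherwise acyclic. The only rings made are the two oxiranes, closed together before the key step and opened one after the other in it.
5. The linchpin comes from 1,5-dichloropentane-2,4-dione by Ru–BINAP hydrogenation, which sets both stereocentres, and KOH ring closure.

Key step: step 4

Assumption: the dichlorodione, 3,4-dimethoxybenzyl chloride, butylmagnesium chloride (THF solution) and chlorotriethylsilane are bought. The sense of induction in step 1 is assigned by analogy with the Ru–BINAP hydrogenation of 4-chloroacetoacetates, where the (S)-ligand gives the (R)-chlorohydrin, and is to be confirmed on the dichlorodiol before going on.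

**Route**

Step 1
Reactants: 1 1,5-dichloropentane-2,4-dione
Product: 2 (2R,4R)-1,5-dichloropentane-2,4-diol
Conditions: H2 (85 atm), RuCl2[(S)-BINAP] (0.2 mol %), MeOH, 100 °C; recrystallisation
Reagents that add atoms: none
Why: Noyori asymmetric hydrogenation of a 1,3-diketone, in which each ketone is reduced on the divalent ruthenium–BINAP hydride while chelated through the neighbouring carbonyl or hydroxyl oxygen, so the (S)-ligand should set both C2 and C4 as R under catalyst control (anti diol), the minor meso isomer being removed by recrystallisation.

Step 2
Reactants: 2 (2R,4R)-1,5-dichloropentane-2,4-diol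
Product: 3 (2R,4R)-1,2:4,5-diepoxypentane
Conditions: KOH (powdered, 3 equiv), Et2O, rt; filtration, careful concentration, bulb-to-bulb distillation
Reagents that add atoms: none
Why: Double intramolecular Williamson etherification (3-exo-tet), in which each alkoxide displaces the adjacent primary chloride, so neither stereocentre is touched and the R,R configuration is carried into the diepoxide.

Step 3
Reactants: 4 3,4-dimethoxybenzyl chloride
Product: 5 3,4-dimethoxybenzylmagnesium chloride (solution, titrated before use)
Conditions: Mg turnings (3 equiv, activated with i-Bu2AlH, 1 mol %), 2-methyltetrahydrofuran, 0 °C, slow addition of 4 (0.3 M)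
Reagents that add atoms: magnesium, [Mg]
Why: Grignard reagent formation by magnesium insertion into the benzylic C–Cl bond, with slow addition of dilute chloride to excess activated metal at 0 °C to hold back Wurtz homocoupling to the bibenzyl.

Step 4
Reactants: 3 (2R,4R)-1,2:4,5-diepoxypentane; 6 butylmagnesium chloride; 7 chlorotriethylsilane; 5 3,4-dimethoxybenzylmagnesium chloride
Product: 11 (3S,5S)-1-(3,4-dimethoxyphenyl)-5-(triethylsilyloxy)decan-3-ol, via chloromagnesium epoxy alkoxide 8 (not isolated), via triethylsilyl epoxy ether 9 (not isolated), via chloromagnesium alkoxide of the product 10 (not isolated)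
Conditions: CuI (10 mol %), THF, −40 °C, 6 (1.0 equiv, syringe pump) into 3 (1.2 equiv), → −20 °C; 7 (1.0 equiv), N-methylimidazole (10 mol %), −20 → 0 °C; CuI (5 mol %), 5 (2.0 equiv), −30 → 0 °C; sat. aq NH4Cl, 0 °C
Reagents that add atoms: butylmagnesium chloride, CCCC[Mg]Cl; chlorotriethylsilane, CC[Si](Cl)(CC)CC; 3,4-dimethoxybenzylmagnesium chloride, COc1ccc(C[Mg]Cl)cc1OC
Why: Proposed new method: a monovalent-copper-catalysed Grignard opening of one oxirane of 3, capture of the chloromagnesium alkoxide 8 by Et3SiCl through the N-silylimidazolium, and a second copper-catalysed opening of 9 by the benzylic reagent 5 are run in one flask, each opening being an SN2 attack of a magnesium cuprate on the unsubstituted oxirane CH2, which forms C6–C7 and then C1–C2. The closest known reaction type is the stepwise copper-catalysed Grignard mono-opening of C2-symmetric 1,2:4,5-diepoxypentane with isolation, separate silylation and a second opening, together with the in-flask capture of magnesium alkoxides by chlorosilanes. No ring is closed, since both oxiranes are opened, and no new stereocentre is made: the carbinol carbons C5 and C3 are not attacked and keep the configuration of 3, the descriptor changing from R to S only because the ranking of their two CH2 neighbours is reversed. Because the two oxiranes of 3 are related by the C2 axis, attack on either gives the same mono-adduct, and the oxygen released first (O5) is the one silylated while the oxygen released second (O3) stays free, so the order of addition alone tells the two hydroxyls apart. The step needs mono- over double opening, which slow addition of 6 as the limiting reagent to an excess of 3 at low temperature should secure. It also needs terminal over internal attack, which the steric preference of the cuprate and the use of chloride reagents (little halohydrin) should secure, and no O5-to-O3 silyl transfer in alkoxide 10, which the covalent magnesium alkoxide, the low temperature and an immediate cold buffered quench should prevent.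

Step 5
Reactants: 11 (3S,5S)-1-(3,4-dimethoxyphenyl)-5-(triethylsilyloxy)decan-3-ol
Product: 12 (3S,5S)-1-(3,4-dimethoxyphenyl)-5-(triethylsilyloxy)decan-3-yl acetate
Conditions: Ac2O (2 equiv), pyridine (4 equiv), DMAP (5 mol %), CH2Cl2, 0 °C → rt
Reagents that add atoms: acetic anhydride, CC(=O)OC(C)=O
Why: DMAP-catalysed acylation of the only free hydroxyl with acetic anhydride, in which only the O–H bond reacts, so the C3 configuration is untouched and the triethylsilyl ether is stable to the basic medium.

Step 6
Reactants: 12 (3S,5S)-1-(3,4-dimethoxyphenyl)-5-(triethylsilyloxy)decan-3-yl acetate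
Product: 13 (3S,5S)-1-(3,4-dimethoxyphenyl)-5-hydroxydecan-3-yl acetate
Conditions: HF·pyridine, pyridine, THF, 0 °C
Reagents that add atoms: none
Why: Fluoride-mediated desilylation under pyridine-buffered, weakly acidic conditions at 0 °C should cleave the triethylsilyl ether without base, which avoids acetate hydrolysis and keeps 1,3-acyl migration from O3 to O5 slow.

**Compound list**

1 | 1,5-dichloropentane-2,4-dione | ClCC(=O)CC(=O)CCl | starting material
2 | (2R,4R)-1,5-dichloropentane-2,4-diol | ClC[C@H](O)C[C@@H](O)CCl | intermediate
3 | (2R,4R)-1,2:4,5-diepoxypentane | C1[C@H](O1)C[C@@H]1CO1 | intermediate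
4 | 3,4-dimethoxybenzyl chloride (4-(chloromethyl)-1,2-dimethoxybenzene) | COc1ccc(CCl)cc1OC | starting material
5 | 3,4-dimethoxybenzylmagnesium chloride | COc1ccc(C[Mg]Cl)cc1OC | intermediate
6 | butylmagnesium chloride | CCCC[Mg]Cl | starting material
7 | chlorotriethylsilane | CC[Si](Cl)(CC)CC | starting material
8 | chloromagnesium (2S)-1-[(2R)-oxiran-2-yl]heptan-2-olate | CCCCC[C@H](O[Mg]Cl)C[C@@H]1CO1 | intermediate
9 | triethyl{[(2S)-1-[(2R)-oxiran-2-yl]heptan-2-yl]oxy}silane | CCCCC[C@H](O[Si](CC)(CC)CC)C[C@@H]1CO1 | intermediate
10 | chloromagnesium (3S,5S)-1-(3,4-dimethoxyphenyl)-5-(triethylsilyloxy)decan-3-olate | CCCCC[C@H](O[Si](CC)(CC)CC)C[C@@H](O[Mg]Cl)CCc1ccc(OC)c(OC)c1 | intermediate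
11 | (3S,5S)-1-(3,4-dimethoxyphenyl)-5-(triethylsilyloxy)decan-3-ol | CCCCC[C@H](O[Si](CC)(CC)CC)C[C@@H](O)CCc1ccc(OC)c(OC)c1 | intermediate
12 | (3S,5S)-1-(3,4-dimethoxyphenyl)-5-(triethylsilyloxy)decan-3-yl acetate | CCCCC[C@H](O[Si](CC)(CC)CC)C[C@@H](OC(C)=O)CCc1ccc(OC)c(OC)c1 | intermediate
13 | (3S,5S)-1-(3,4-dimethoxyphenyl)-5-hydroxydecan-3-yl acetate | CCCCC[C@H](O)C[C@H](CCc1ccc(OC)c(OC)c1)OC(C)=O | target

**Step count**

Total: 6 steps. Longest linear sequence: 5 steps (steps 1, 2, 4, 5, 6 from 1); step 3 is a one-step side branch from 4.

**Steps most likely to fail**

1. Step 4. What may go wrong: over-opening of the diepoxide by the first Grignard reagent; incomplete capture of the chloromagnesium alkoxide by the chlorosilane, so that the two oxygens are not cleanly told apart; consumption of the benzylic reagent by leftover chlorosilane; and O-to-O silyl transfer in the final alkoxide. In the one-flask run the doubly butylated by-product should end as a non-polar bis-silyl ether and surplus 3 as a polar bis-benzylated diol, both separable from 11. Fallback, all known chemistry: the sequence is split into three isolated operations. From 3, used in threefold excess with the surplus recovered by distillation, BuMgCl and CuI (10 mol %) in THF at −40 °C followed by NH4Cl work-up should give the purified epoxy alcohol (2S)-1-[(2R)-oxiran-2-yl]heptan-2-ol F1. Et3SiCl and imidazole in DMF convert it into 9, now isolated. 9 is then opened in a separate flask with 5 and CuI (10 mol %) at −30 °C and quenched cold, coming back to the route at 11.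

2. Step 3. What may go wrong: Wurtz homocoupling during magnesium insertion into the electron-rich benzylic chloride, leaving too little active reagent, and decay of the benzylic organocopper before it opens the oxirane. Fallback: the benzyl anion is replaced by a sulfone-stabilised carbanion. From 4, displacement with PhSO2Na in DMF should give 3,4-dimethoxybenzyl phenyl sulfone F2. Deprotonated with n-BuLi in THF/DMPU at −78 °C and warmed, it opens the terminal carbon of isolated 9 (taken from step 4 stopped after the silylation stage, or from the fallback above). This gives (3R,5S)-1-(3,4-dimethoxyphenyl)-1-(phenylsulfonyl)-5-(triethylsilyloxy)decan-3-ol F3 as both C1 epimers; the spatial arrangement is that of 11, and the C3 descriptor changes only because the sulfonyl-bearing branch outranks C4. Reductive desulfonylation with Na/Hg and Na2HPO4 in MeOH/THF at −20 °C then comes back to the route at 11.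

3. Step 1. What may go wrong: incomplete catalyst control in the second ketone reduction (meso diol), hydrogenolysis of C–Cl bonds at the temperature the chloro ketone needs, and dependence on high-pressure equipment. Fallback: resolution instead of asymmetric reduction. From 1, NaBH4 in MeOH at −20 °C should give 1,5-dichloropentane-2,4-diol F4 as a stereoisomer mixture, and KOH in Et2O closes it to 1,2:4,5-diepoxypentane F5, likewise a stereoisomer mixture. Jacobsen hydrolytic kinetic resolution follows, with H2O (1.1 equiv) and the trivalent cobalt complex [N,N′-bis(3,5-di-tert-butylsalicylidene)-1,2-cyclohexanediaminato]Co(OAc) (1 mol %), 0 °C → rt. The catalyst enantiomer is the one that hydrolyses (S)-configured oxiranes, expected to be the (R,R)-complex by analogy with simple 1-alkyl oxiranes. The meso isomer should become (2S)-3-[(2R)-oxiran-2-yl]propane-1,2-diol F6 and the S,S isomer (2S,4S)-pentane-1,2,4,5-tetraol F7, both left in the pot. The untouched R,R diepoxide is distilled off, coming back to the route at 3.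

**Further compounds**

F1 | step 4 | (2S)-1-[(2R)-oxiran-2-yl]heptan-2-ol | CCCCC[C@H](O)C[C@@H]1CO1
F2 | step 3 | 3,4-dimethoxybenzyl phenyl sulfone | COc1ccc(CS(=O)(=O)c2ccccc2)cc1OC
F3 | step 3 | (3R,5S)-1-(3,4-dimethoxyphenyl)-1-(phenylsulfonyl)-5-(triethylsilyloxy)decan-3-ol (both C1 epimers) | CCCCC[C@H](O[Si](CC)(CC)CC)C[C@@H](O)CC(c1ccc(OC)c(OC)c1)S(=O)(=O)c1ccccc1
F4 | step 1 | 1,5-dichloropentane-2,4-diol (stereoisomer mixture) | ClCC(O)CC(O)CCl
F5 | step 1 | 1,2:4,5-diepoxypentane (stereoisomer mixture) | C1OC1CC1CO1
F6 | step 1 | (2S)-3-[(2R)-oxiran-2-yl]propane-1,2-diol | OC[C@@H](O)C[C@@H]1CO1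
F7 | step 1 | (2S,4S)-pentane-1,2,4,5-tetraol | OC[C@@H](O)C[C@H](O)CO
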